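**Proposed synthesis of Peruvinide A (13): ring A built onto the ring-B phenol by ketene capture and polyketide-type aromatisation**

## Analysis of the target

Peruvinide A (13) is a depside: two benzene rings joined by one aryl ester, with no stereocentre. Ring A is a 2-hydroxy-4-methoxy-6-propylbenzoyl unit, numbered C1 (bearing the ester carbonyl carbon C7), C2 (OH), C3 (H), C4 (OMe), C5 (H) and C6 (propyl). Ring B is methyl 2,4-dihydroxy-3,6-dimethylbenzoate, numbered C1' (CO2Me), C2' (OH), C3' (CH3), C4' (its oxygen O4' carries C7), C5' (H) and C6' (CH3). The feature that invites the strategy is the string C7–C1–C2(O)–C3–C4(O)–C5–C6–propyl of ring A. Oxygen sits on every second carbon, which is the mark of a folded 3,5,7-trioxodecanoyl chain (a butanoyl-primed tetraketide) whose aldol bond is C1–C6. The sensitive groups are the aryl ester C7–O4' (an active ester, open to alkoxides, amines and transesterification), the methyl ester, and two phenols (O2–H and O2'–H), each held in a hydrogen bond to a neighbouring ester carbonyl. The difficulty is hindrance and differentiation, not stereochemistry: C7 lies between two ortho substituents, O4' lies beside the C3' methyl group, and of the four phenolic oxygens one is acylated, one methylated and two are free.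

## Retrosynthetic reasoning

**13 to 12.** The O4–CH3 bond of ring A is cut last. In 12 the C4 hydroxyl is the only phenol that is not locked in a hydrogen bond to a carbonyl, so a single methylation at the end needs no protecting group. This also leaves ring A in the 2,4-dihydroxy form that a polyketide-type aromatisation delivers directly.

**12 to 10 (through 11).** The C1–C6 bond of ring A is cut in the retro-aldol sense and water is added back. This opens ring A to the triketo aryl ester 10, in which every ring-A carbon is present as a linear chain already attached to O4' of ring B. The forward reaction has to close the ring by aldol addition of the carbon next to the ester onto the butanoyl ketone, and then aromatise by dehydration.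

**10 to 9 and 8, and 9 to 7.** The ester bond C7–O4' is cut so that C7 becomes the ketene carbon of acylketene 9 and ring B becomes the free phenol 8, a catalogue compound. A ketene needs no coupling agent and is small enough to reach the hindered O4'. Ketene 9 is masked as dioxinone 7, from which it is released on heating by loss of the isopropylidene ketone. The ester bond and ring A are therefore both made from 7 and 8 in one flask, and ring A never exists as a separate hindered acid.

**7 to 4 and 5.** The bond between the butanoyl carbonyl and the adjacent chain methylene is cut. The forward reaction is acylation of the terminal carbanion of dianion 6 (from ketone 4) with N-methoxy-N-methylamide 5, which stops cleanly at the ketone.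

**4 to 1 and 2 (through 3).** The bond between the acetyl carbonyl and the C6 side-chain carbon of the dioxinone is cut. The forward reaction is C-acylation of lithium dienolate 3, made from the catalogue dioxinone 1, with acetyl chloride 2.

## Alternatives that were turned down

**Alternative 1: the textbook depside esterification.** The C7–O4' bond is cut to 2-hydroxy-4-methoxy-6-propylbenzoic acid A1 and phenol 8, which would be joined with an anhydride or carbodiimide activator. It was turned down for three reasons:
- A1 is not a commodity. It would have to be made from 5-propylbenzene-1,3-diol A2 in about four operations (carboxylation, ester protection, selective O-methylation, deprotection), so the route is longer than the one proposed.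
- The coupling joins a carboxyl flanked by two ortho substituents to a phenol flanked by a methyl group.
- The free C2 hydroxyl of A1 can act as a competing nucleophile, which usually forces a benzyl ether and a final hydrogenolysis.

**Alternative 2: ring A by Diels–Alder reaction and aromatisation.** The C1–C2 and C5–C6 bonds of ring A are cut to the alkynoate methyl 4-(hex-2-ynoyloxy)-2-hydroxy-3,6-dimethylbenzoate A3 and the silyl ketene acetal diene 1,3-dimethoxy-1-(trimethylsilyloxy)buta-1,3-diene A4. Cycloaddition followed by loss of methanol and silanol would give 13 with the C4 methoxy group already in place and the right regiochemistry. It was turned down for three reasons: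
- A β-alkyl alkynoate with a single activating group is a weak dienophile and would need temperatures at which A4 decomposes.
- The free O2'–H of A3 would protonate or desilylate the ketene acetal, and the diene can attack the aryl ester carbonyl.
- A3 must itself be made by esterifying 8, so the hindered ester bond is still formed the classical way.

**Alternative 3: oxygen insertion into a benzophenone.** The C7–O4' bond is formed by Baeyer–Villiger oxidation of methyl 2-hydroxy-4-(2-hydroxy-4-methoxy-6-propylbenzoyl)-3,6-dimethylbenzoate A5 with a peracid. It was turned down for three reasons: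
- The migratory preference is wrong. Ring A carries an ortho hydroxyl and a para methoxy donor relative to its ipso carbon, whereas the ipso carbon of ring B is para to the ester. Ring A would migrate and give the reversed ester 2-hydroxy-4-methoxy-6-propylphenyl 3-hydroxy-4-(methoxycarbonyl)-2,5-dimethylbenzoate A6.
- Electron-rich phenols are oxidised by peracids (Dakin-type and quinone-forming pathways).
- A5 would need a Friedel–Crafts union of two hindered arenes.

Key step: step 3

Remark on the chemistry: 1, 2, 5 and 8 are taken as catalogue chemicals (8 is the fragrance compound methyl atrarate); the target has no stereocentre.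

## Route

Step 1
Reactants: 1 2,2,6-trimethyl-4H-1,3-dioxin-4-one; 2 acetyl chloride
Product: 4 2,2-dimethyl-6-(2-oxopropyl)-4H-1,3-dioxin-4-one, via lithium dienolate 3 (not isolated)
Conditions: 1 (2 equiv), LiN(SiMe3)2 (2 equiv), THF, −78 °C; then 2 (1 equiv), −78 °C; aq NH4Cl
Reagents that add atoms: none
Why: LiN(SiMe3)2 removes a proton from the C6 methyl group of 1 to give the cross-conjugated dienolate 3, which is acylated at its exocyclic γ-carbon by 2 (vinylogous Claisen-type C-acylation); 4 is more acidic than 1, so 3 is used in twofold excess and the surplus returns as 1 on work-up.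

Step 2
Reactants: 4 2,2-dimethyl-6-(2-oxopropyl)-4H-1,3-dioxin-4-one; 5 N-methoxy-N-methylbutanamide
Product: 7 6-(2,4-dioxoheptyl)-2,2-dimethyl-4H-1,3-dioxin-4-one, via dilithium dianion 6 (not isolated)
Conditions: LiN(i-Pr)2 (2.2 equiv), THF, −78 °C; then 5, −78 → −40 °C; 1 M aq HCl
Reagents that add atoms: none
Why: Two equivalents of LiN(i-Pr)2 convert 4 into dianion 6, whose last-formed terminal carbanion is the most nucleophilic site (β-dicarbonyl dianion principle) and adds to amide 5 (Weinreb ketone synthesis); the chelated tetrahedral adduct holds until the acidic quench, so 7 should form without double addition and with the dioxinone intact.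

Step 3
Reactants: 7 6-(2,4-dioxoheptyl)-2,2-dimethyl-4H-1,3-dioxin-4-one; 8 methyl 2,4-dihydroxy-3,6-dimethylbenzoate
Product: 12 methyl 4-[(2,4-dihydroxy-6-propylbenzoyl)oxy]-2-hydroxy-3,6-dimethylbenzoate, via acylketene 9 (not isolated), via triketo aryl ester 10 (not isolated), via aldol adduct 11 (not isolated)
Conditions: 8 (1.5 equiv), PhMe (concentrated), 110 °C; then Et3N, CH2Cl2, 0 °C → rt; dilute aq HCl work-up
Reagents that add atoms: none
Why: At 110 °C 7 undergoes a retro-[4+2] fragmentation that expels acetone and gives acylketene 9, whose ketene carbon (the later C7) is captured by the free O4'–H of 8 to give 10, so the depside bond C7–O4' forms without any activating agent. Et3N then enolises 10, and the carbon between the ester and the first ketone (the later C1) adds to the butanoyl ketone carbon (the later C6) in a 6-(enolexo)-exo-trig aldol reaction that closes carbocyclic ring A as 11; β-elimination of water and enolisation of the two remaining ketones give the aromatic ring and make the sequence irreversible. The closest known reaction types are the thermolysis of 6-substituted dioxinones to acylketenes with capture by alcohols or phenols, and the base-mediated aldol aromatisation of 3,5,7-trioxoalkanoates to β-resorcylates, which is the laboratory copy of polyketide folding. No stereocentre is set, since the two in 11 are lost on aromatisation. Site selectivity in 8 comes from the substrate: O2'–H is tied in a hydrogen bond to the methyl ester carbonyl and sits between the C3' methyl group and the ester, so only O4'–H should add to the ketene. Capture between molecules has to beat capture of the ketene by the enol oxygen of its own β-diketone, which is why 8 is used in excess at high concentration. The aldol mode has to beat the Claisen mode and lactonisation, both of which would expel 8; the ketone is the better electrophile, and a weak amine base in an aprotic solvent is the setting in which such triketo esters are known to take the aldol path.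

Step 4
Reactants: 12 methyl 4-[(2,4-dihydroxy-6-propylbenzoyl)oxy]-2-hydroxy-3,6-dimethylbenzoate
Product: 13 Peruvinide A, methyl 2-hydroxy-4-[(2-hydroxy-4-methoxy-6-propylbenzoyl)oxy]-3,6-dimethylbenzoate
Conditions: MeI (1.1 equiv), K2CO3 (1.1 equiv), acetone, rt
Reagents that add atoms: iodomethane, CI
Why: Williamson-type O-methylation under weak-base control: in 12 the C4 hydroxyl of ring A is the only phenol not held in a six-membered hydrogen bond to an ester carbonyl and is the most acidic (para to the C7 carbonyl), so one equivalent of base and MeI should alkylate it alone; its phenolate also lowers the electrophilicity of the depside carbonyl, which protects the aryl ester.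

## Compound list

1 | 2,2,6-trimethyl-4H-1,3-dioxin-4-one | CC1=CC(=O)OC(C)(C)O1 | starting material
2 | acetyl chloride | CC(Cl)=O | starting material
3 | lithium 2,2-dimethyl-6-methylidene-6H-1,3-dioxin-4-olate (lithium dienolate of 1, formed in the flask) | [Li+].C=C1C=C([O-])OC(C)(C)O1 | intermediate
4 | 2,2-dimethyl-6-(2-oxopropyl)-4H-1,3-dioxin-4-one | CC(=O)CC1=CC(=O)OC(C)(C)O1 | intermediate
5 | N-methoxy-N-methylbutanamide | CCCC(=O)N(C)OC | starting material
6 | dilithium dianion of 4 (formed in the flask; geometry of the exocyclic double bond not defined) | [Li+].[Li+].C=C([O-])C=C1C=C([O-])OC(C)(C)O1 | intermediate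
7 | 6-(2,4-dioxoheptyl)-2,2-dimethyl-4H-1,3-dioxin-4-one | CCCC(=O)CC(=O)CC1=CC(=O)OC(C)(C)O1 | intermediate
8 | methyl 2,4-dihydroxy-3,6-dimethylbenzoate | COC(=O)c1c(C)cc(O)c(C)c1O | starting material
9 | 3,5,7-trioxodec-1-en-1-one (acylketene, formed in the flask) | CCCC(=O)CC(=O)CC(=O)C=C=O | intermediate
10 | methyl 2-hydroxy-3,6-dimethyl-4-[(3,5,7-trioxodecanoyl)oxy]benzoate (formed in the flask) | CCCC(=O)CC(=O)CC(=O)CC(=O)Oc1cc(C)c(C(=O)OC)c(O)c1C | intermediate
11 | methyl 2-hydroxy-4-[(2-hydroxy-4,6-dioxo-2-propylcyclohexane-1-carbonyl)oxy]-3,6-dimethylbenzoate (formed in the flask; mixture of stereoisomers, both centres lost on aromatisation) | CCCC1(O)CC(=O)CC(=O)C1C(=O)Oc1cc(C)c(C(=O)OC)c(O)c1C | intermediate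
12 | methyl 4-[(2,4-dihydroxy-6-propylbenzoyl)oxy]-2-hydroxy-3,6-dimethylbenzoate | CCCc1cc(O)cc(O)c1C(=O)Oc1cc(C)c(C(=O)OC)c(O)c1C | intermediate
13 | Peruvinide A | CCCc1cc(OC)cc(O)c1C(=O)Oc1cc(C)c(C(=O)OC)c(O)c1C | target

## Step count and risk

Total step count: 4. Longest linear sequence: 4 steps (1 → 4 → 7 → 12 → 13).

**Step 3 (key step).** Two processes are most likely to go wrong. The first is capture of the ketene by the enol oxygen of its own β-diketone instead of by the less nucleophilic, hindered phenol. The second, on base treatment, is ring closure in the Claisen or lactone mode with expulsion of the phenol, because the aryl ester is an active ester. The fallback sets out from 7 and comes back at 13; it aromatises first and forms the ester second. Treating 7 with Et3N in CH2Cl2 without heating should effect the same aldol aromatisation with the dioxinone retained, giving 7-hydroxy-2,2-dimethyl-5-propyl-4H-1,3-benzodioxin-4-one F1. Its only phenol is methylated (MeI, K2CO3, acetone) to 7-methoxy-2,2-dimethyl-5-propyl-4H-1,3-benzodioxin-4-one F2. F2 is then opened at its carbonyl by 8 under base (NaH, THF–DMF, warming); O4' attacks as the more acidic, unchelated phenol and the ketal leaves as acetone, which should give 13 directly.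

**Step 2.** The likely failures are incomplete second deprotonation, proton transfer from the more acidic product to dianion 6, and decay of the dianion on warming before the amide has been consumed. The fallback sets out from 1 and comes back at 7; it brings in the butanoyl group by soft enolisation in place of a dianion. Lithium dienolate 3 (from 1 as in step 1) is acylated with allyl 3-chloro-3-oxopropanoate to give allyl 4-(2,2-dimethyl-4-oxo-4H-1,3-dioxin-6-yl)-3-oxobutanoate F3. Treatment with MgCl2, pyridine and butanoyl chloride in CH2Cl2 at 0 °C acylates the carbon between ketone and ester to give allyl 2-butanoyl-4-(2,2-dimethyl-4-oxo-4H-1,3-dioxin-6-yl)-3-oxobutanoate F4. Pd(PPh3)4 (zerovalent palladium) with morpholine in THF then removes the allyl group, and the β-keto acid loses carbon dioxide to give 7.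

**Step 4.** The likely failure is loss of site selectivity: once the C4 phenolate is consumed, methylation can continue at the chelated O2–H or O2'–H. The fallback sets out from 12 and comes back at 13; it reverses the selection principle from nucleophilicity to chelation. All three phenols are methylated (excess MeI, K2CO3, DMF) to give methyl 4-[(2,4-dimethoxy-6-propylbenzoyl)oxy]-2-methoxy-3,6-dimethylbenzoate F5. BCl3 in CH2Cl2 at −78 → 0 °C then cleaves only the two methyl ethers ortho to a carbonyl, through boron chelation, and leaves the C4 methyl ether, which gives 13.

## Further compounds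

F1 | step 3 | 7-hydroxy-2,2-dimethyl-5-propyl-4H-1,3-benzodioxin-4-one | CCCc1cc(O)cc2OC(C)(C)OC(=O)c12
F2 | step 3 | 7-methoxy-2,2-dimethyl-5-propyl-4H-1,3-benzodioxin-4-one | CCCc1cc(OC)cc2OC(C)(C)OC(=O)c12
F3 | step 2 | allyl 4-(2,2-dimethyl-4-oxo-4H-1,3-dioxin-6-yl)-3-oxobutanoate | C=CCOC(=O)CC(=O)CC1=CC(=O)OC(C)(C)O1
F4 | step 2 | allyl 2-butanoyl-4-(2,2-dimethyl-4-oxo-4H-1,3-dioxin-6-yl)-3-oxobutanoate (racemic, enolisable centre) | C=CCOC(=O)C(C(=O)CCC)C(=O)CC1=CC(=O)OC(C)(C)O1
F5 | step 4 | methyl 4-[(2,4-dimethoxy-6-propylbenzoyl)oxy]-2-methoxy-3,6-dimethylbenzoate | CCCc1cc(OC)cc(OC)c1C(=O)Oc1cc(C)c(C(=O)OC)c(OC)c1C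
A1 | alternative 1 | 2-hydroxy-4-methoxy-6-propylbenzoic acid | CCCc1cc(OC)cc(O)c1C(=O)O
A2 | alternative 1 | 5-propylbenzene-1,3-diol | CCCc1cc(O)cc(O)c1
A3 | alternative 2 | methyl 4-(hex-2-ynoyloxy)-2-hydroxy-3,6-dimethylbenzoate | CCCC#CC(=O)Oc1cc(C)c(C(=O)OC)c(O)c1C
A4 | alternative 2 | 1,3-dimethoxy-1-(trimethylsilyloxy)buta-1,3-diene (geometry at C1=C2 not defined) | C=C(OC)C=C(OC)O[Si](C)(C)C
A5 | alternative 3 | methyl 2-hydroxy-4-(2-hydroxy-4-methoxy-6-propylbenzoyl)-3,6-dimethylbenzoate | CCCc1cc(OC)cc(O)c1C(=O)c1cc(C)c(C(=O)OC)c(O)c1C
A6 | alternative 3 | 2-hydroxy-4-methoxy-6-propylphenyl 3-hydroxy-4-(methoxycarbonyl)-2,5-dimethylbenzoate | CCCc1cc(OC)cc(O)c1OC(=O)c1cc(C)c(C(=O)OC)c(O)c1C
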